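**Retrosynthetic overview**
- The target is a (3S)-isoflavanone. C3 is set after the skeleton is complete, by enantioselective protonation of the 4-silyloxy-2H-chromene (the silyl enol ether of the isoflavanone); desilylation of the two phenols then gives the target.
- Ring C is closed in one operation by a formal cationic [4+2] union that forms C2–C3 and C4–C4a. The partners are an aryloxymethyl cation of ring A (O1=C2 with C8a=C4a, a 2-oxadiene) and an aryl siloxyalkyne (C3≡C4, a masked aryl ketene) that carries rings B and D.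
- Enabling feature: C2 is a methylene on the aryl oxygen O1, so it can be ionized from an O,O-acetal. C4a of the phloroglucinol-type ring A lies ortho to O1 and to the 5-OMe and para to O7, so it is a strong carbon nucleophile exactly where the acyl carbon C4 must arrive.
- Ring order: rings A and B are bought as arenes; ring D (dimethylpyran on ring B) is made first by a propargyl ether Claisen cascade; ring C is made last.
- Fragments: the siloxyalkyne comes from methyl 3,4-dihydroxybenzoate (4 steps), the cation precursor (a pivaloyloxymethyl ether) from 5-methoxyresorcinol (2 steps).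

Key step: step 7

Assumption: the sense of induction of the BINOL-derived acid in step 8 is taken by analogy with silyl enol ethers of 2-aryl cycloalkanones; the antipodal catalyst is equally available and is used if the proton proves to be delivered to the other face of C3.

Step 1
Reactants: 1 methyl 3,4-dihydroxybenzoate
Product: 2 methyl 3-hydroxy-4-[(2-methylbut-3-yn-2-yl)oxy]benzoate
Conditions: 3-chloro-3-methylbut-1-yne (1.1 equiv), K2CO3, KI (cat.), acetone, reflux, Ar
Reagents that add atoms: 3-chloro-3-methylbut-1-yne, CC(C)(Cl)C#C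
Why: Phenol O-propargylation; the 4-OH, para to the ester, is the more acidic phenol, so its phenoxide should form and be alkylated selectively.

Step 2
Reactants: 2 methyl 3-hydroxy-4-[(2-methylbut-3-yn-2-yl)oxy]benzoate
Product: 5 methyl 8-hydroxy-2,2-dimethyl-2H-chromene-6-carboxylate, via allenylphenol 3 (not isolated), via ortho-quinone methide 4 (not isolated)
Conditions: PhNEt2, 185 °C
Reagents that add atoms: none
Why: Aromatic propargyl Claisen rearrangement to the only free ortho carbon, then 1,5-hydrogen shift and oxa-6π electrocyclization, should close ring D as the 2,2-dimethylchromene.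

Step 3
Reactants: 5 methyl 8-hydroxy-2,2-dimethyl-2H-chromene-6-carboxylate
Product: 6 methyl 2,2-dimethyl-8-(triisopropylsilyloxy)-2H-chromene-6-carboxylate
Conditions: i-Pr3SiCl, imidazole, DMF, rt
Reagents that add atoms: triisopropylsilyl chloride, CC(C)[Si](Cl)(C(C)C)C(C)C
Why: Standard silylation of a phenol gives an aryl silyl ether that tolerates organolithiums and Lewis acids at low temperature and is removable without base.

Step 4
Reactants: 6 methyl 2,2-dimethyl-8-(triisopropylsilyloxy)-2H-chromene-6-carboxylate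
Product: 9 triisopropyl({[2,2-dimethyl-8-(triisopropylsilyloxy)-2H-chromen-6-yl]ethynyl}oxy)silane (aryl siloxyalkyne), via lithium dibromoenolate 7 (not isolated), via lithium ynolate 8 (not isolated)
Conditions: CH2Br2, LiTMP (lithium 2,2,6,6-tetramethylpiperidide), THF, −78 °C; LiN(SiMe3)2; n-BuLi, −78 °C → rt; i-Pr3SiOTf, −78 → 0 °C
Reagents that add atoms: dibromomethane, BrCBr; triisopropylsilyl triflate, CC(C)[Si](OS(=O)(=O)C(F)(F)F)(C(C)C)C(C)C
Why: Kowalski ester homologation stopped at the ynolate stage: dibromomethyllithium acylation, bromine–lithium exchange and 1,2-aryl shift of the carbenoid give the lithium ynolate, which the bulky silyl triflate should trap on oxygen.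

Step 5
Reactants: 10 5-methoxyresorcinol (5-methoxybenzene-1,3-diol)
Product: 11 3-methoxy-5-(triisopropylsilyloxy)phenol
Conditions: i-Pr3SiCl (1.0 equiv), imidazole, DMF, 0 °C
Reagents that add atoms: triisopropylsilyl chloride, CC(C)[Si](Cl)(C(C)C)C(C)C
Why: Statistical monosilylation of a symmetric diol, from which unreacted diol and the bis-silyl ether can be separated and recycled.

Step 6
Reactants: 11 3-methoxy-5-(triisopropylsilyloxy)phenol
Product: 12 [3-methoxy-5-(triisopropylsilyloxy)phenoxy]methyl 2,2-dimethylpropanoate (aryl pivaloyloxymethyl ether)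
Conditions: NaH, DMF, 0 °C; ClCH2OPiv, 0 °C → rt
Reagents that add atoms: chloromethyl pivalate, CC(C)(C)C(=O)OCCl
Why: Williamson-type O-alkylation of the phenoxide at the chloromethyl carbon installs C2 on O1 as an ionizable O,O-acetal.

Step 7
Reactants: 12 [3-methoxy-5-(triisopropylsilyloxy)phenoxy]methyl 2,2-dimethylpropanoate; 9 aryl siloxyalkyne
Product: 15 3-[2,2-dimethyl-8-(triisopropylsilyloxy)-2H-chromen-6-yl]-5-methoxy-4,7-bis(triisopropylsilyloxy)-2H-chromene, via aryloxymethyl oxocarbenium triflate 13 (not isolated), via silyl ketenium triflate 14 (not isolated)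
Conditions: 9 (1.3 equiv), 2,6-di-tert-butyl-4-methylpyridine (1.2 equiv), Me3SiOTf (1.1 equiv, slow addition), CH2Cl2, −78 → −40 °C; Et3N quench
Reagents that add atoms: none
Why: Proposed new method: Me3SiOTf silylates the pivalate of 12 and ionizes it to the aryloxymethyl oxocarbenium ion 13, a cationic 2-oxadiene (C2=O1+–C8a=C4a); its CH2 terminus is attacked by the aryl-bearing β-carbon of siloxyalkyne 9 (C2–C3 bond) to give the silyl ketenium ion 14, which is captured at its sp carbon by the ortho carbon C4a of ring A (C4–C4a bond) and rearomatized by the hindered pyridine, a stepwise formal [4+2] cycloaddition overall. The closest known reaction types are the oxa-Povarov reaction of aryl oxocarbenium ions with alkenes to chromans, the Povarov-type annulation of N-aryl iminium ions with ynamides, and the acid-promoted intramolecular arene–siloxyalkyne carbocyclization through silyl ketenium ions; the pairing of an aryl oxocarbenium ion with a siloxyalkyne has not been shown. Ring C closes in a six-membered Friedel–Crafts mode that is exo to the C=O+ bond of the ketenium ion (6-exo-dig) and leaves C3=C4 endocyclic, whereas closure through O1 would need a strained four-membered oxetenium ion and is not expected. No stereocentre is formed, because C3 leaves the step as the sp2 carbon of the enol ether; it is set in step 8. The step needs capture of 13 by the alkyne and not by ring A of a second molecule, which the much higher π-nucleophilicity of the siloxyalkyne, its excess and the slow addition of Me3SiOTf at −78 °C should secure. It also needs closure at the ortho carbon flanked by OMe and not at the one flanked by the silyl ether, which the bulk of the triisopropylsilyl group and the peri strain it would meet with the C4 silyloxy group should secure.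

Step 8
Reactants: 15 3-[2,2-dimethyl-8-(triisopropylsilyloxy)-2H-chromen-6-yl]-5-methoxy-4,7-bis(triisopropylsilyloxy)-2H-chromene
Product: 16 (3S)-3-[2,2-dimethyl-8-(triisopropylsilyloxy)-2H-chromen-6-yl]-5-methoxy-7-(triisopropylsilyloxy)chroman-4-one
Conditions: (R)-3,3'-bis(2,4,6-triisopropylphenyl)-1,1'-binaphthyl-2,2'-diyl N-triflyl thiophosphoramide (5 mol%), PhOH (1.2 equiv), toluene, 0 °C
Reagents that add atoms: none
Why: Chiral Brønsted acid-catalysed enantioselective protonation of the silyl enol ether of an α-aryl cyclic ketone: the chiral acid should deliver the proton to the Re face of C3 (giving 3S, spatially the analogue of an (R)-2-aryl cycloalkanone), and phenol takes up the enol silyl group and regenerates the acid.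

Step 9
Reactants: 16 (3S)-3-[2,2-dimethyl-8-(triisopropylsilyloxy)-2H-chromen-6-yl]-5-methoxy-7-(triisopropylsilyloxy)chroman-4-one
Product: 17 (3S)-7-hydroxy-3-(8-hydroxy-2,2-dimethyl-2H-chromen-6-yl)-5-methoxychroman-4-one (target)
Conditions: KHF2, MeOH/THF, rt
Reagents that add atoms: none
Why: Bifluoride cleavage of the two aryl silyl ethers in a weakly acidic, non-enolizing medium should leave the C3 stereocentre, the chromene double bond and the methyl ether untouched.

**Compound list**
1 | methyl 3,4-dihydroxybenzoate | COC(=O)c1ccc(O)c(O)c1 | starting material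
2 | methyl 3-hydroxy-4-[(2-methylbut-3-yn-2-yl)oxy]benzoate | COC(=O)c1ccc(OC(C)(C)C#C)c(O)c1 | intermediate
3 | methyl 3,4-dihydroxy-5-(3-methylbuta-1,2-dien-1-yl)benzoate (allenylphenol) | COC(=O)c1cc(O)c(O)c(C=C=C(C)C)c1 | intermediate
4 | methyl 5-hydroxy-3-(3-methylbut-2-enylidene)-4-oxocyclohexa-1,5-diene-1-carboxylate (ortho-quinone methide) | COC(=O)C1=CC(=CC=C(C)C)C(=O)C(O)=C1 | intermediate
5 | methyl 8-hydroxy-2,2-dimethyl-2H-chromene-6-carboxylate | COC(=O)c1cc(O)c2OC(C)(C)C=Cc2c1 | intermediate
6 | methyl 2,2-dimethyl-8-(triisopropylsilyloxy)-2H-chromene-6-carboxylate | COC(=O)c1cc(O[Si](C(C)C)(C(C)C)C(C)C)c2OC(C)(C)C=Cc2c1 | intermediate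
7 | lithium 2,2-dibromo-1-[2,2-dimethyl-8-(triisopropylsilyloxy)-2H-chromen-6-yl]ethenolate (lithium dibromoenolate) | [Li]OC(=C(Br)Br)c1cc(O[Si](C(C)C)(C(C)C)C(C)C)c2OC(C)(C)C=Cc2c1 | intermediate
8 | lithium 2-[2,2-dimethyl-8-(triisopropylsilyloxy)-2H-chromen-6-yl]ethynolate (lithium ynolate) | [Li]OC#Cc1cc(O[Si](C(C)C)(C(C)C)C(C)C)c2OC(C)(C)C=Cc2c1 | intermediate
9 | triisopropyl({[2,2-dimethyl-8-(triisopropylsilyloxy)-2H-chromen-6-yl]ethynyl}oxy)silane (aryl siloxyalkyne) | CC(C)[Si](OC#Cc1cc(O[Si](C(C)C)(C(C)C)C(C)C)c2OC(C)(C)C=Cc2c1)(C(C)C)C(C)C | intermediate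
10 | 5-methoxyresorcinol (5-methoxybenzene-1,3-diol) | COc1cc(O)cc(O)c1 | starting material
11 | 3-methoxy-5-(triisopropylsilyloxy)phenol | COc1cc(O)cc(O[Si](C(C)C)(C(C)C)C(C)C)c1 | intermediate
12 | [3-methoxy-5-(triisopropylsilyloxy)phenoxy]methyl 2,2-dimethylpropanoate | COc1cc(OCOC(=O)C(C)(C)C)cc(O[Si](C(C)C)(C(C)C)C(C)C)c1 | intermediate
13 | [3-methoxy-5-(triisopropylsilyloxy)phenyl](methylidene)oxonium triflate (aryloxymethyl oxocarbenium triflate) | COc1cc([O+]=C)cc(O[Si](C(C)C)(C(C)C)C(C)C)c1.[O-]S(=O)(=O)C(F)(F)F | intermediate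
14 | O-triisopropylsilyl ketenium triflate carrying the aryloxymethyl group and the chromenyl group on the terminal carbon (silyl ketenium triflate) | COc1cc(OCC(=C=[O+][Si](C(C)C)(C(C)C)C(C)C)c2cc(O[Si](C(C)C)(C(C)C)C(C)C)c3OC(C)(C)C=Cc3c2)cc(O[Si](C(C)C)(C(C)C)C(C)C)c1.[O-]S(=O)(=O)C(F)(F)F | intermediate
15 | 3-[2,2-dimethyl-8-(triisopropylsilyloxy)-2H-chromen-6-yl]-5-methoxy-4,7-bis(triisopropylsilyloxy)-2H-chromene | COc1cc(O[Si](C(C)C)(C(C)C)C(C)C)cc2OCC(c3cc(O[Si](C(C)C)(C(C)C)C(C)C)c4OC(C)(C)C=Cc4c3)=C(O[Si](C(C)C)(C(C)C)C(C)C)c12 | intermediate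
16 | (3S)-3-[2,2-dimethyl-8-(triisopropylsilyloxy)-2H-chromen-6-yl]-5-methoxy-7-(triisopropylsilyloxy)chroman-4-one | COc1cc(O[Si](C(C)C)(C(C)C)C(C)C)cc2c1C(=O)[C@@H](c1cc(O[Si](C(C)C)(C(C)C)C(C)C)c3c(c1)C=CC(C)(C)O3)CO2 | intermediate
17 | (3S)-7-hydroxy-3-(8-hydroxy-2,2-dimethyl-2H-chromen-6-yl)-5-methoxychroman-4-one | COc1cc(O)cc2c1C(=O)[C@@H](c1cc(O)c3c(c1)C=CC(C)(C)O3)CO2 | target

**Step count**
Total steps: 9. Longest linear sequence: 7 (steps 1, 2, 3, 4, 7, 8, 9).

**Steps most likely to fail**

1. Step 7 (proposed new method). What may go wrong: the aryloxymethyl cation may be captured by ring A of a second molecule (oligomerization); the siloxyalkyne may be protonated and lost to adventitious acid; the product enol ether may be alkylated again; the ring may close at the wrong ortho carbon. Fallback with known reactions, setting out from 6 (and using 12) and coming back at 15: the Kowalski homologation of 6 is run as in step 4 but the ynolate 8 is quenched with dilute aqueous acid to give 2-[2,2-dimethyl-8-(triisopropylsilyloxy)-2H-chromen-6-yl]acetic acid F1. This is converted with LiN(SiMe3)2 and Me3SiCl into its bis(trimethylsilyl) ketene acetal F2. A Mukaiyama-type alkylation of F2 with 12 (Me3SiOTf, CH2Cl2, −78 °C, aqueous work-up) should give the racemic 2-aryl-3-aryloxypropanoic acid F3. Intramolecular Friedel–Crafts acylation through the mixed anhydride (trifluoroacetic anhydride, CH2Cl2, 0 °C) closes ring C to the racemic bis-silyl isoflavanone F4. Enol silylation (i-Pr3SiOTf, Et3N, CH2Cl2) returns to 15.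

2. Step 8. What may go wrong: slow transfer of the bulky enol silyl group may make the C3 protonation reversible and erode the enantioselectivity, and the acid may enolize the product. Fallback setting out from 15 and coming back at 16: hydrolysis of the enol ether (dilute HCl, THF) gives the racemic bis-silyl isoflavanone F5 (the same constitution as F4). Asymmetric transfer hydrogenation with dynamic kinetic resolution (RuCl(p-cymene)[(S,S)-TsDPEN], HCO2H/Et3N, 40 °C) should give the cis-(3S,4S)-3-[2,2-dimethyl-8-(triisopropylsilyloxy)-2H-chromen-6-yl]-5-methoxy-7-(triisopropylsilyloxy)chroman-4-ol F6; the (S,S) catalyst sets 4S, hydride arrives anti to the aryl group, and C3 epimerizes under the basic medium. Oxidation of the alcohol with Dess–Martin periodinane (NaHCO3, CH2Cl2, 0 °C) returns the ketone 16 without touching C3.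

3. Step 4. What may go wrong: incomplete carbenoid rearrangement, silylation of the ynolate on carbon instead of oxygen, or hydrolysis of the siloxyalkyne during isolation. Fallback setting out from 6 and coming back at 9: reduction with i-Bu2AlH (CH2Cl2, −78 °C) gives [2,2-dimethyl-8-(triisopropylsilyloxy)-2H-chromen-6-yl]methanol F7. Oxidation with MnO2 gives 2,2-dimethyl-8-(triisopropylsilyloxy)-2H-chromene-6-carbaldehyde F8. Colvin homologation with lithiated Me3SiCHN2 (THF, −78 °C → rt) gives 6-ethynyl-2,2-dimethyl-8-(triisopropylsilyloxy)-2H-chromene F9. Deprotonation with LiN(SiMe3)2 and oxidation with lithium tert-butyl peroxide (THF, −78 → 0 °C) gives the ynolate 8, which is silylated on oxygen with i-Pr3SiOTf to return to 9.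

Further compounds
F1 | step 7 | 2-[2,2-dimethyl-8-(triisopropylsilyloxy)-2H-chromen-6-yl]acetic acid | OC(=O)Cc1cc(O[Si](C(C)C)(C(C)C)C(C)C)c2OC(C)(C)C=Cc2c1
F2 | step 7 | bis(trimethylsilyl) ketene acetal of F1 | C[Si](C)(C)OC(O[Si](C)(C)C)=Cc1cc(O[Si](C(C)C)(C(C)C)C(C)C)c2OC(C)(C)C=Cc2c1
F3 | step 7 | racemic 2-[2,2-dimethyl-8-(triisopropylsilyloxy)-2H-chromen-6-yl]-3-[3-methoxy-5-(triisopropylsilyloxy)phenoxy]propanoic acid | COc1cc(OCC(C(=O)O)c2cc(O[Si](C(C)C)(C(C)C)C(C)C)c3OC(C)(C)C=Cc3c2)cc(O[Si](C(C)C)(C(C)C)C(C)C)c1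
F4 | step 7 | racemic 3-[2,2-dimethyl-8-(triisopropylsilyloxy)-2H-chromen-6-yl]-5-methoxy-7-(triisopropylsilyloxy)chroman-4-one | COc1cc(O[Si](C(C)C)(C(C)C)C(C)C)cc2c1C(=O)C(c1cc(O[Si](C(C)C)(C(C)C)C(C)C)c3c(c1)C=CC(C)(C)O3)CO2
F5 | step 8 | racemic 3-[2,2-dimethyl-8-(triisopropylsilyloxy)-2H-chromen-6-yl]-5-methoxy-7-(triisopropylsilyloxy)chroman-4-one | COc1cc(O[Si](C(C)C)(C(C)C)C(C)C)cc2c1C(=O)C(c1cc(O[Si](C(C)C)(C(C)C)C(C)C)c3c(c1)C=CC(C)(C)O3)CO2
F6 | step 8 | (3S,4S)-3-[2,2-dimethyl-8-(triisopropylsilyloxy)-2H-chromen-6-yl]-5-methoxy-7-(triisopropylsilyloxy)chroman-4-ol | COc1cc(O[Si](C(C)C)(C(C)C)C(C)C)cc2c1[C@@H](O)[C@@H](c1cc(O[Si](C(C)C)(C(C)C)C(C)C)c3c(c1)C=CC(C)(C)O3)CO2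
F7 | step 4 | [2,2-dimethyl-8-(triisopropylsilyloxy)-2H-chromen-6-yl]methanol | OCc1cc(O[Si](C(C)C)(C(C)C)C(C)C)c2OC(C)(C)C=Cc2c1
F8 | step 4 | 2,2-dimethyl-8-(triisopropylsilyloxy)-2H-chromene-6-carbaldehyde | O=Cc1cc(O[Si](C(C)C)(C(C)C)C(C)C)c2OC(C)(C)C=Cc2c1
F9 | step 4 | 6-ethynyl-2,2-dimethyl-8-(triisopropylsilyloxy)-2H-chromene | C#Cc1cc(O[Si](C(C)C)(C(C)C)C(C)C)c2OC(C)(C)C=Cc2c1
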